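The route rests on disconnecting ring B at C9–C10. An Ireland–Claisen rearrangement of a δ-lactone joins the quaternary C10 to its neighbour C9 and, in the same operation, contracts the lactone to carbocyclic ring B with a Δ5 alkene and relays the C6 carbinol configuration to C10. The step exploits the fact that C10 is an all-carbon quaternary centre bonded to C9, which sits next to the 3-hydroxy-3-methyl (mevalonate-type) carbon C8 of ring B. Its precursor is a (4R,6S) 4-methyl-4-silyloxy δ-lactone that carries at C6 the tetrasubstituted ring A cyclohexene, with C3 masked as a dioxolane. Bromide installation, C9 inversion, oxocene closure and epoxidation follow.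

Key step: step 10

Remarks on the chemistry:
- Lactone and decalin atoms carry labdane numbers (C1–C10 decalin, C11 on C9, C17 = methyl on C8, C20 = methyl on C10); β is the face of the C20 methyl group. Compounds 12–22 are named as drimanes (C11 on C9; the C8 methyl is part of the parent).
- C3 travels as a dioxolane, so ring A is achiral and all absolute configuration stems from the allylboration in step 5.
- Assumption: an equatorial C11 flanked by the axial C17 and C20 methyl groups has no reliable thermodynamic preference, so C9 is corrected by kinetic protonation (step 18), not by equilibration.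

Step 1
Reactants: 1 2,2-dimethylcyclohexane-1,3-dione
Product: 2 6,6-dimethyl-1,4-dioxaspiro[4.5]decan-7-one
Conditions: HOCH2CH2OH (1.05 equiv), TsOH·H2O (cat.), benzene, reflux, Dean–Stark trap
Reagents that add atoms: ethylene glycol, OCCO
Why: Acid-catalysed ketalisation that should stop at the monoketal, because the first dioxolane and the gem-dimethyl group shield the second carbonyl.

Step 2
Reactants: 2 6,6-dimethyl-1,4-dioxaspiro[4.5]decan-7-one
Product: 3 6,6,8-trimethyl-1,4-dioxaspiro[4.5]decan-7-one (racemic)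
Conditions: LiN(iPr)2, THF, −78 °C; MeI, −78 → 0 °C
Reagents that add atoms: iodomethane, CI
Why: Kinetic lithium enolate alkylation; the ketone can enolise only toward C10, and the stereocentre made there is erased in step 3.

Step 3
Reactants: 3 6,6,8-trimethyl-1,4-dioxaspiro[4.5]decan-7-one
Product: 4 6,6,8-trimethyl-1,4-dioxaspiro[4.5]dec-7-en-7-yl trifluoromethanesulfonate
Conditions: LiN(iPr)2, THF, −78 → 0 °C; PhNTf2, 0 °C → rt
Reagents that add atoms: N-phenylbis(trifluoromethanesulfonimide), O=S(=O)(N(c1ccccc1)S(=O)(=O)C(F)(F)F)C(F)(F)F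
Why: Enol triflate formation; the single α-hydrogen forces the tetrasubstituted C5=C10 enolate, which is O-sulfonylated.

Step 4
Reactants: 4 6,6,8-trimethyl-1,4-dioxaspiro[4.5]dec-7-en-7-yl trifluoromethanesulfonate
Product: 5 6,6,8-trimethyl-1,4-dioxaspiro[4.5]dec-7-ene-7-carbaldehyde
Conditions: Pd(OAc)2 (cat.), dppp, CO (1 atm), Et3SiH, Et3N, DMF, 70 °C
Reagents that add atoms: carbon monoxide, [C-]#[O+]
Why: Palladium-catalysed reductive carbonylation (formylation) of an enol triflate: zerovalent palladium inserts into the C–OTf bond, CO inserts, and the silane reduces the acylpalladium to the enal.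

Step 5
Reactants: 5 6,6,8-trimethyl-1,4-dioxaspiro[4.5]dec-7-ene-7-carbaldehyde
Product: 6 (1S)-1-(6,6,8-trimethyl-1,4-dioxaspiro[4.5]dec-7-en-7-yl)but-3-en-1-ol
Conditions: Ipc2B(allyl) (commercial solution in pentane) of the handedness that delivers the S alcohol, Et2O, −78 °C; then aq. NaOH, H2O2, 0 °C → rt
Reagents that add atoms: B-allyldiisopinocampheylborane (configuration not encoded in the SMILES), C=CCB(C1CC2CC(C2(C)C)C1C)C1CC2CC(C2(C)C)C1C
Why: Brown allylboration through a closed chair (Zimmerman–Traxler) transition state; the isopinocampheyl groups direct allyl to the Si face of the aldehyde, which sets C6 as S by reagent control.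

Step 6
Reactants: 6 (1S)-1-(6,6,8-trimethyl-1,4-dioxaspiro[4.5]dec-7-en-7-yl)but-3-en-1-ol
Product: 7 (4S)-4-hydroxy-4-(6,6,8-trimethyl-1,4-dioxaspiro[4.5]dec-7-en-7-yl)butan-2-one
Conditions: PdCl2 (cat.), CuCl, O2 (1 atm), DMF/H2O (7:1), rt
Reagents that add atoms: water, O
Why: Tsuji–Wacker oxidation; Markovnikov hydroxypalladation of the terminal alkene gives the methyl ketone (C8 with its methyl C17), while the crowded tetrasubstituted ring alkene does not bind divalent palladium.

Step 7
Reactants: 7 (4S)-4-hydroxy-4-(6,6,8-trimethyl-1,4-dioxaspiro[4.5]dec-7-en-7-yl)butan-2-one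
Product: 8 (1S)-3-oxo-1-(6,6,8-trimethyl-1,4-dioxaspiro[4.5]dec-7-en-7-yl)butyl bromoacetate
Conditions: BrCH2COBr, pyridine, CH2Cl2, −20 → 0 °C
Reagents that add atoms: bromoacetyl bromide, BrCC(Br)=O
Why: O-acylation of the hindered secondary carbinol by a reactive acyl bromide; pyridine at low temperature is too weak a base to trigger β-elimination of the β-acyloxy ketone.

Step 8
Reactants: 8 (1S)-3-oxo-1-(6,6,8-trimethyl-1,4-dioxaspiro[4.5]dec-7-en-7-yl)butyl bromoacetate
Product: 9 (4R,6S)-4-hydroxy-4-methyl-6-(6,6,8-trimethyl-1,4-dioxaspiro[4.5]dec-7-en-7-yl)tetrahydro-2H-pyran-2-one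
Conditions: SmI2 (2.2 equiv), THF, −78 °C
Reagents that add atoms: none
Why: Samarium-mediated intramolecular Reformatsky reaction; the trivalent samarium enolate and the ketone oxygen are bridged in a chair in which the C6 substituent and the ketone methyl are equatorial, so the new C8 hydroxyl is axial and trans to the cyclohexenyl group (8R, methyl cis to the cyclohexenyl group).

Step 9
Reactants: 9 (4R,6S)-4-hydroxy-4-methyl-6-(6,6,8-trimethyl-1,4-dioxaspiro[4.5]dec-7-en-7-yl)tetrahydro-2H-pyran-2-one
Product: 10 (4R,6S)-4-methyl-4-(triethylsilyloxy)-6-(6,6,8-trimethyl-1,4-dioxaspiro[4.5]dec-7-en-7-yl)tetrahydro-2H-pyran-2-one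
Conditions: Et3SiOTf, 2,6-lutidine, CH2Cl2, −78 → 0 °C
Reagents that add atoms: triethylsilyl trifluoromethanesulfonate, CC[Si](CC)(CC)OS(=O)(=O)C(F)(F)F
Why: Silyl triflate silylation of the tertiary alcohol, needed because the later C11 aldehyde would otherwise be a retro-aldol-prone β-hydroxy aldehyde.

Step 10
Reactants: 10 (4R,6S)-4-methyl-4-(triethylsilyloxy)-6-(6,6,8-trimethyl-1,4-dioxaspiro[4.5]dec-7-en-7-yl)tetrahydro-2H-pyran-2-one
Product: 13 3,3-ethylenedioxy-8α-(triethylsilyloxy)-9-epi-drim-5-en-11-oic acid (C11 carboxyl α; 8R,9S,10R), via silyl ketene acetal 11 (not isolated), via trimethylsilyl ester 12 (not isolated)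
Conditions: Me3SiCl/Et3N (1:1, premixed), THF, −78 °C; LiN(iPr)2 added dropwise, −78 °C → rt; solvent switch to toluene, 100 °C; aq. citric acid work-up
Reagents that add atoms: chlorotrimethylsilane, C[Si](C)(C)Cl (its silyl group is carried by 11 and 12 only and is lost on work-up)
Why: Deprotonation of 10 in the presence of Me3SiCl gives the cyclic silyl ketene acetal 11, whose allyl vinyl ether array C9=C11–O–C6–C5=C10 undergoes a concerted suprafacial [3,3]-sigmatropic shift that forms C9–C10 and breaks C6–O to give silyl ester 12, hydrolysed to 13 on work-up. The closest known reaction type is the Ireland–Claisen rearrangement of 6-alkenyl δ-lactone and dioxanone silyl ketene acetals to cyclohexene carboxylic acids and dihydropyrans. Ring B (C5, C6, C7, C8, C9, C10) closes by this sigmatropic C–C bond formation as a lactone-to-carbocycle ring contraction; because C6 and C9 are tied by the C7–C8 bridge, only a boat-like, bicyclo[2.2.2]-type array is possible. C10 is set by suprafacial transfer of the 6S carbinol configuration (C9 bonds to the alkene face from which the C6–O bond departs), and C9 is set by the ring-fixed ketene acetal geometry, which places the carboxyl cis to the C8 silyloxy group and trans to the C20 methyl group (the 9-epimer, corrected in step 18); C8 is a spectator. The step needs silylation and rearrangement to outrun β-elimination of the C8 silyloxy group, which the internal silyl chloride quench at −78 °C should secure, and it needs the crowded C9–C10 bond to form, which the intramolecular concerted shift with no competing chair and no ionic intermediate should allow.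

Step 11
Reactants: 13 3,3-ethylenedioxy-8α-(triethylsilyloxy)-9-epi-drim-5-en-11-oic acid
Product: 14 methyl 3,3-ethylenedioxy-8α-(triethylsilyloxy)-9-epi-drim-5-en-11-oate
Conditions: Me3SiCHN2, MeOH/toluene (1:4), 0 °C → rt
Reagents that add atoms: (trimethylsilyl)diazomethane, C[Si](C)(C)C=[N+]=[N-]
Why: Carboxylate O-alkylation by the diazoalkane, which is insensitive to the crowding around C9; the ester masks C11 through the ring A chemistry.

Step 12
Reactants: 14 methyl 3,3-ethylenedioxy-8α-(triethylsilyloxy)-9-epi-drim-5-en-11-oate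
Product: 15 methyl 3-oxo-8α-(triethylsilyloxy)-9-epi-drim-5-en-11-oate
Conditions: pyridinium p-toluenesulfonate (cat.), acetone/H2O (10:1), 55 °C
Reagents that add atoms: water, O
Why: Acid-catalysed dioxolane hydrolysis under conditions mild enough for the tertiary triethylsilyl ether; the quaternary C4 keeps the ketone out of conjugation with the Δ5 alkene.

Step 13
Reactants: 15 methyl 3-oxo-8α-(triethylsilyloxy)-9-epi-drim-5-en-11-oate
Product: 16 methyl 8α-(triethylsilyloxy)-3-(trifluoromethylsulfonyloxy)-9-epi-drima-2,5-dien-11-oate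
Conditions: KN(SiMe3)2, THF, −78 °C; PhNTf2, −78 → 0 °C
Reagents that add atoms: N-phenylbis(trifluoromethanesulfonimide), O=S(=O)(N(c1ccccc1)S(=O)(=O)C(F)(F)F)C(F)(F)F
Why: Kinetic enolate O-triflation; C4 is quaternary, so only the C2 enolate can form, and the hindered C9–H of the ester is far less acidic than the ketone.

Step 14
Reactants: 16 methyl 8α-(triethylsilyloxy)-3-(trifluoromethylsulfonyloxy)-9-epi-drima-2,5-dien-11-oate
Product: 17 methyl 3-bromo-8α-(triethylsilyloxy)-9-epi-drima-2,5-dien-11-oate
Conditions: Ni(OAc)2·4H2O (cat.), 1,5-cyclooctadiene, Zn (cat.), LiBr, THF/DMA, rt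
Reagents that add atoms: lithium bromide, [Li+].[Br-]
Why: Nickel-catalysed triflate-to-bromide exchange of an enol triflate: zerovalent nickel inserts into the C–OTf bond, bromide replaces triflate on nickel, and C–Br reductive elimination releases the alkenyl bromide.

Step 15
Reactants: 17 methyl 3-bromo-8α-(triethylsilyloxy)-9-epi-drima-2,5-dien-11-oate
Product: 18 methyl 3β-bromo-8α-(triethylsilyloxy)-9-epi-driman-11-oate (5αH, trans-decalin)
Conditions: Mn(dpm)3 (cat.), PhSiH3, tBuOOH, iPrOH, rt
Reagents that add atoms: none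
Why: Mukaiyama-type metal-hydride hydrogen-atom-transfer hydrogenation, known to reduce haloalkenes without loss of halide; H adds to C6 and C2, and the tertiary C5 radical and the α-bromo C3 radical should each take up hydrogen on the α face, opposite the axial C20 and 4β methyl groups, which gives the trans ring fusion and the equatorial 3β bromide.

Step 16
Reactants: 18 methyl 3β-bromo-8α-(triethylsilyloxy)-9-epi-driman-11-oate
Product: 19 3β-bromo-8α-(triethylsilyloxy)-9-epi-driman-11-ol
Conditions: iBu2AlH (3 equiv), CH2Cl2, −78 → 0 °C; aq. potassium sodium tartrate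
Reagents that add atoms: none
Why: Aluminium hydride reduction of the ester to the primary alcohol; this hydride leaves the neopentyl secondary bromide and the silyl ether untouched.

Step 17
Reactants: 19 3β-bromo-8α-(triethylsilyloxy)-9-epi-driman-11-ol
Product: 20 3β-bromo-8α-(triethylsilyloxy)-9-epi-driman-11-al (9α-CHO, axial)
Conditions: Dess–Martin periodinane, NaHCO3, CH2Cl2, 0 °C → rt
Reagents that add atoms: none
Why: Dess–Martin oxidation of the primary alcohol under buffered, non-basic conditions.

Step 18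
Reactants: 20 3β-bromo-8α-(triethylsilyloxy)-9-epi-driman-11-al
Product: 22 3β-bromo-8α-(triethylsilyloxy)driman-11-al (9β-CHO, 9αH), via potassium enolate 21 (not isolated)
Conditions: KN(SiMe3)2 (1.3 equiv), THF, −78 → −40 °C; transfer into AcOH/THF at −78 °C
Reagents that add atoms: none
Why: Enolisation followed by kinetic protonation; the β face of the exocyclic enolate is flanked by the axial C17 and C20 methyl groups, so the proton should arrive on the α face and leave C11 β (equatorial), while the equatorial C8–O bond lies in the nodal plane of the enolate in the locked chair and so resists β-elimination.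

Step 19
Reactants: 22 3β-bromo-8α-(triethylsilyloxy)driman-11-al
Product: 23 3β-bromo-8α-(triethylsilyloxy)-13,14,15,16-tetranorlabd-11-ene (vinyl group on C9)
Conditions: Ph3PCH3Br, KN(SiMe3)2 (slight deficit), THF, 0 °C; then 22, −78 → 0 °C
Reagents that add atoms: methyltriphenylphosphonium bromide, C[P+](c1ccccc1)(c1ccccc1)c1ccccc1.[Br-]
Why: Wittig methylenation; with no excess base present the non-stabilised ylide should add to the aldehyde at low temperature faster than it enolises it, so C9 keeps its configuration and is no longer epimerisable afterwards.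

Step 20
Reactants: 23 3β-bromo-8α-(triethylsilyloxy)-13,14,15,16-tetranorlabd-11-ene
Product: 25 3β-bromo-8α-(triethylsilyloxy)-15-norlabd-13-ene (C13 isopropenyl terminus), via B-alkyl-9-BBN borane 24 (not isolated)
Conditions: 9-BBN dimer, THF, rt → 50 °C; then 2-bromopropene, Pd(dppf)Cl2 (cat.), AsPh3, Cs2CO3, DMF/H2O, 50 °C
Reagents that add atoms: 9-borabicyclo[3.3.1]nonane, B1C2CCCC1CCC2 (carried by 24 only); 2-bromopropene, CC(Br)=C
Why: Anti-Markovnikov hydroboration places boron on C12, and a B-alkyl Suzuki–Miyaura coupling with the alkenyl bromide forms C12–C13; the unactivated secondary alkyl bromide does not undergo oxidative addition under these conditions.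

Step 21
Reactants: 25 3β-bromo-8α-(triethylsilyloxy)-15-norlabd-13-ene
Product: 26 3β-bromo-15-norlabd-13-en-8α-ol
Conditions: Bu4NF, THF, rt → 40 °C
Reagents that add atoms: none
Why: Fluoride desilylation of the tertiary silyl ether; the equatorial bromide has no anti-periplanar hydrogen and a blocked backside, so it should be inert to fluoride.

Step 22
Reactants: 26 3β-bromo-15-norlabd-13-en-8α-ol
Product: 27 8α-allyloxy-3β-bromo-15-norlabd-13-ene
Conditions: KH, 18-crown-6 (cat.), THF, 0 °C; allyl bromide, 0 °C → rt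
Reagents that add atoms: allyl bromide, C=CCBr
Why: Williamson etherification of the tertiary potassium alkoxide with a reactive allylic bromide.

Step 23
Reactants: 27 8α-allyloxy-3β-bromo-15-norlabd-13-ene
Product: 28 (13Z)-3β-bromo-8α,15-epoxylabd-13-ene (trans-fused oxocene)
Conditions: second-generation Grubbs catalyst (cat.), 1,4-benzoquinone (cat.), toluene (high dilution), 80 °C
Reagents that add atoms: none
Why: Ring-closing metathesis; the ruthenium carbene should load on the allyl ether and close the eight-membered ring onto the 1,1-disubstituted alkene, helped by the gauche trans-diequatorial C8–O and C9–C11 bonds, and the ring size enforces the Z alkene.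

Step 24
Reactants: 28 (13Z)-3β-bromo-8α,15-epoxylabd-13-ene
Product: 29 (3S,5R,8R,9R,10S,13R,14S)-3-bromo-8,15:13,14-diepoxylabdane (CNP0311742.2)
Conditions: mCPBA, NaHCO3, CH2Cl2, 0 °C
Reagents that add atoms: meta-chloroperoxybenzoic acid, OOC(=O)c1cccc(Cl)c1
Why: Prilezhaev epoxidation of the only alkene; the oxocene should prefer the conformer with C12 anti to C10 and C15 anti to the axial C17 methyl, which folds C13=C14 below the α face with its inner face toward ring B, so the peracid should add to the outer face and give 13R,14S.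

Compound list
1 | 2,2-dimethylcyclohexane-1,3-dione | CC1(C)C(=O)CCCC1=O | starting material
2 | 6,6-dimethyl-1,4-dioxaspiro[4.5]decan-7-one | CC1(C)C(=O)CCCC12OCCO2 | intermediate
3 | 6,6,8-trimethyl-1,4-dioxaspiro[4.5]decan-7-one (racemic) | CC1CCC2(OCCO2)C(C)(C)C1=O | intermediate
4 | 6,6,8-trimethyl-1,4-dioxaspiro[4.5]dec-7-en-7-yl trifluoromethanesulfonate | CC1=C(OS(=O)(=O)C(F)(F)F)C(C)(C)C2(CC1)OCCO2 | intermediate
5 | 6,6,8-trimethyl-1,4-dioxaspiro[4.5]dec-7-ene-7-carbaldehyde | CC1=C(C=O)C(C)(C)C2(CC1)OCCO2 | intermediate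
6 | (1S)-1-(6,6,8-trimethyl-1,4-dioxaspiro[4.5]dec-7-en-7-yl)but-3-en-1-ol | C=CC[C@H](O)C1=C(C)CCC2(OCCO2)C1(C)C | intermediate
7 | (4S)-4-hydroxy-4-(6,6,8-trimethyl-1,4-dioxaspiro[4.5]dec-7-en-7-yl)butan-2-one | CC(=O)C[C@H](O)C1=C(C)CCC2(OCCO2)C1(C)C | intermediate
8 | (1S)-3-oxo-1-(6,6,8-trimethyl-1,4-dioxaspiro[4.5]dec-7-en-7-yl)butyl bromoacetate | CC(=O)C[C@H](OC(=O)CBr)C1=C(C)CCC2(OCCO2)C1(C)C | intermediate
9 | (4R,6S)-4-hydroxy-4-methyl-6-(6,6,8-trimethyl-1,4-dioxaspiro[4.5]dec-7-en-7-yl)tetrahydro-2H-pyran-2-one | O=C1C[C@](C)(O)C[C@H](O1)C2=C(C)CCC3(OCCO3)C2(C)C | intermediate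
10 | (4R,6S)-4-methyl-4-(triethylsilyloxy)-6-(6,6,8-trimethyl-1,4-dioxaspiro[4.5]dec-7-en-7-yl)tetrahydro-2H-pyran-2-one | O=C1C[C@](C)(O[Si](CC)(CC)CC)C[C@H](O1)C2=C(C)CCC3(OCCO3)C2(C)C | intermediate (key-step precursor)
11 | (2S,4R)-4-methyl-4-(triethylsilyloxy)-6-(trimethylsilyloxy)-2-(6,6,8-trimethyl-1,4-dioxaspiro[4.5]dec-7-en-7-yl)-3,4-dihydro-2H-pyran | C[Si](C)(C)OC1=C[C@](C)(O[Si](CC)(CC)CC)C[C@H](O1)C2=C(C)CCC3(OCCO3)C2(C)C | intermediate (not isolated)
12 | trimethylsilyl 3,3-ethylenedioxy-8α-(triethylsilyloxy)-9-epi-drim-5-en-11-oate | CC1(C)C3(OCCO3)CC[C@]2(C)[C@H](C(=O)O[Si](C)(C)C)[C@](C)(O[Si](CC)(CC)CC)CC=C12 | intermediate (not isolated)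
13 | 3,3-ethylenedioxy-8α-(triethylsilyloxy)-9-epi-drim-5-en-11-oic acid (8R,9S,10R) | CC1(C)C3(OCCO3)CC[C@]2(C)[C@H](C(=O)O)[C@](C)(O[Si](CC)(CC)CC)CC=C12 | intermediate (key-step product)
14 | methyl 3,3-ethylenedioxy-8α-(triethylsilyloxy)-9-epi-drim-5-en-11-oate | CC1(C)C3(OCCO3)CC[C@]2(C)[C@H](C(=O)OC)[C@](C)(O[Si](CC)(CC)CC)CC=C12 | intermediate
15 | methyl 3-oxo-8α-(triethylsilyloxy)-9-epi-drim-5-en-11-oate | CC1(C)C(=O)CC[C@]2(C)[C@H](C(=O)OC)[C@](C)(O[Si](CC)(CC)CC)CC=C12 | intermediate
16 | methyl 8α-(triethylsilyloxy)-3-(trifluoromethylsulfonyloxy)-9-epi-drima-2,5-dien-11-oate | CC1(C)C(OS(=O)(=O)C(F)(F)F)=CC[C@]2(C)[C@H](C(=O)OC)[C@](C)(O[Si](CC)(CC)CC)CC=C12 | intermediate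
17 | methyl 3-bromo-8α-(triethylsilyloxy)-9-epi-drima-2,5-dien-11-oate | CC1(C)C(Br)=CC[C@]2(C)[C@H](C(=O)OC)[C@](C)(O[Si](CC)(CC)CC)CC=C12 | intermediate
18 | methyl 3β-bromo-8α-(triethylsilyloxy)-9-epi-driman-11-oate | CC1(C)[C@@H](Br)CC[C@]2(C)[C@H](C(=O)OC)[C@](C)(O[Si](CC)(CC)CC)CC[C@@H]12 | intermediate
19 | 3β-bromo-8α-(triethylsilyloxy)-9-epi-driman-11-ol | CC1(C)[C@@H](Br)CC[C@]2(C)[C@H](CO)[C@](C)(O[Si](CC)(CC)CC)CC[C@@H]12 | intermediate
20 | 3β-bromo-8α-(triethylsilyloxy)-9-epi-driman-11-al | CC1(C)[C@@H](Br)CC[C@]2(C)[C@H](C=O)[C@](C)(O[Si](CC)(CC)CC)CC[C@@H]12 | intermediate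
21 | potassium enolate of 20 (C9=C11, geometry not specified) | CC1(C)[C@@H](Br)CC[C@]2(C)C(=C[O-])[C@](C)(O[Si](CC)(CC)CC)CC[C@@H]12.[K+] | intermediate (not isolated)
22 | 3β-bromo-8α-(triethylsilyloxy)driman-11-al (9αH) | CC1(C)[C@@H](Br)CC[C@]2(C)[C@@H](C=O)[C@](C)(O[Si](CC)(CC)CC)CC[C@@H]12 | intermediate
23 | 3β-bromo-8α-(triethylsilyloxy)-13,14,15,16-tetranorlabd-11-ene | CC1(C)[C@@H](Br)CC[C@]2(C)[C@@H](C=C)[C@](C)(O[Si](CC)(CC)CC)CC[C@@H]12 | intermediate
24 | 12-(9-borabicyclo[3.3.1]nonan-9-yl)-3β-bromo-8α-(triethylsilyloxy)-13,14,15,16-tetranorlabdane | CC1(C)[C@@H](Br)CC[C@]2(C)[C@@H](CCB3C4CCCC3CCC4)[C@](C)(O[Si](CC)(CC)CC)CC[C@@H]12 | intermediate (not isolated)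
25 | 3β-bromo-8α-(triethylsilyloxy)-15-norlabd-13-ene | CC1(C)[C@@H](Br)CC[C@]2(C)[C@@H](CCC(C)=C)[C@](C)(O[Si](CC)(CC)CC)CC[C@@H]12 | intermediate
26 | 3β-bromo-15-norlabd-13-en-8α-ol | CC1(C)[C@@H](Br)CC[C@]2(C)[C@@H](CCC(C)=C)[C@](C)(O)CC[C@@H]12 | intermediate
27 | 8α-allyloxy-3β-bromo-15-norlabd-13-ene | CC1(C)[C@@H](Br)CC[C@]2(C)[C@@H](CCC(C)=C)[C@](C)(OCC=C)CC[C@@H]12 | intermediate
28 | (13Z)-3β-bromo-8α,15-epoxylabd-13-ene | CC1(C)[C@@H](Br)CC[C@]2(C)[C@H]3CC/C(C)=C\CO[C@]3(C)CC[C@@H]12 | intermediate
29 | (3S,5R,8R,9R,10S,13R,14S)-3-bromo-8,15:13,14-diepoxylabdane | CC1(C)[C@@H](Br)CC[C@]2(C)[C@H]3CC[C@@]4(C)O[C@H]4CO[C@]3(C)CC[C@@H]12 | target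

Total step count: 24. Longest linear sequence: 24 steps (the route is linear from 1).

Steps most likely to fail

1. Step 10. The lactone enolate may expel the C8 silyloxy group before it is silylated, or the silyl ketene acetal may decompose (C-silylation, hydrolysis, ionisation of the allylic C6–O bond) faster than the crowded boat array can bring C9 onto the fully substituted C10, where the C17 and C20 methyl groups become 1,3-diaxial. The fallback sets out from 10 and comes back at 13; it replaces the enolate-derived ketene acetal by a neutral cyclic enol ether, so no enolate is ever formed and higher temperatures can be used. Reduction of 10 with iBu2AlH at −78 °C should give the lactol (4R,6S)-4-methyl-4-(triethylsilyloxy)-6-(6,6,8-trimethyl-1,4-dioxaspiro[4.5]dec-7-en-7-yl)tetrahydro-2H-pyran-2-ol F1. Dehydration through its mesylate (MsCl, Et3N) should give the cyclic enol ether (2S,4R)-4-methyl-4-(triethylsilyloxy)-2-(6,6,8-trimethyl-1,4-dioxaspiro[4.5]dec-7-en-7-yl)-3,4-dihydro-2H-pyran F2. Thermal Claisen rearrangement of this 2-alkenyl dihydropyran (base-washed sealed tube, o-dichlorobenzene, about 200 °C; known carbocyclisation type for 6-alkenyl glycals) should pass through the same boat array to 3,3-ethylenedioxy-8α-(triethylsilyloxy)-9-epi-drim-5-en-11-al F3. Pinnick oxidation (NaClO2, NaH2PO4, 2-methyl-2-butene) then gives acid 13.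

2. Step 18. Enolisation of the hindered aldehyde may be incomplete, protonation may not be face-selective enough, or the 9β aldehyde may drift back under later basic conditions. The fallback sets out from 20 and comes back at 22; it forms the C9–H bond by hydrogenation of a neutral enol ether instead of by protonation of an enolate, and fixes C9 before the aldehyde is regenerated. Soft enolisation (Et3SiOTf, Et3N) should give the enol ether 3β-bromo-8α,11-bis(triethylsilyloxy)drim-9(11)-ene F4. Heterogeneous hydrogenation (H2, Pd/C, EtOAc), with hydrogen delivered to the α face away from the two axial methyl groups, should give 3β-bromo-8α,11-bis(triethylsilyloxy)drimane F5. Selective removal of the primary silyl ether (pyridinium p-toluenesulfonate, MeOH, 0 °C) should give 3β-bromo-8α-(triethylsilyloxy)driman-11-ol F6, and buffered Dess–Martin oxidation returns 22.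

3. Step 24. If the oxocene reacts through a second conformer, the peracid may add to the other alkene face. The fallback sets out from 28 and comes back at 29; it places the oxygen on the face opposite to the one an electrophile attacks directly. NBS in aqueous THF should form the bromonium ion on the exposed face, and water opens it at the tertiary C13 from the inner face to give the bromohydrin 3β,14-dibromo-8α,15-epoxylabdan-13-ol F7. K2CO3 in MeOH then closes the epoxide with inversion at C14 to give 29.

Further compounds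
F1 | step 10 | (4R,6S)-4-methyl-4-(triethylsilyloxy)-6-(6,6,8-trimethyl-1,4-dioxaspiro[4.5]dec-7-en-7-yl)tetrahydro-2H-pyran-2-ol (anomer mixture) | OC1C[C@](C)(O[Si](CC)(CC)CC)C[C@H](O1)C2=C(C)CCC3(OCCO3)C2(C)C
F2 | step 10 | (2S,4R)-4-methyl-4-(triethylsilyloxy)-2-(6,6,8-trimethyl-1,4-dioxaspiro[4.5]dec-7-en-7-yl)-3,4-dihydro-2H-pyran | C1=C[C@](C)(O[Si](CC)(CC)CC)C[C@H](O1)C2=C(C)CCC3(OCCO3)C2(C)C
F3 | step 10 | 3,3-ethylenedioxy-8α-(triethylsilyloxy)-9-epi-drim-5-en-11-al | CC1(C)C3(OCCO3)CC[C@]2(C)[C@H](C=O)[C@](C)(O[Si](CC)(CC)CC)CC=C12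
F4 | step 18 | 3β-bromo-8α,11-bis(triethylsilyloxy)drim-9(11)-ene | CC1(C)[C@@H](Br)CC[C@]2(C)C(=CO[Si](CC)(CC)CC)[C@](C)(O[Si](CC)(CC)CC)CC[C@@H]12
F5 | step 18 | 3β-bromo-8α,11-bis(triethylsilyloxy)drimane (9αH) | CC1(C)[C@@H](Br)CC[C@]2(C)[C@@H](CO[Si](CC)(CC)CC)[C@](C)(O[Si](CC)(CC)CC)CC[C@@H]12
F6 | step 18 | 3β-bromo-8α-(triethylsilyloxy)driman-11-ol (9αH) | CC1(C)[C@@H](Br)CC[C@]2(C)[C@@H](CO)[C@](C)(O[Si](CC)(CC)CC)CC[C@@H]12
F7 | step 24 | 3β,14-dibromo-8α,15-epoxylabdan-13-ol (13-hydroxyl on the face of the later epoxide, 14-bromide anti to it) | CC1(C)[C@@H](Br)CC[C@]2(C)[C@H]3CC[C@@](C)(O)[C@H](Br)CO[C@]3(C)CC[C@@H]12
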